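**Overview**
1. Ring B (C5–C6–C7–C8–C9–C10) is opened at C6–C7. The C6 carbinol next to C7, which carries the C11(=C13H2)–C12 acrylic acid, is a homoallylic alcohol: the retron of a 2-carboxyallyl metal (C13–C11–C7) adding to a C6 aldehyde on C5.
2. The (Z)-2-(bromomethyl)enoate arm on C10 comes from a Baylis–Hillman reaction of the C7 α-silyloxy aldehyde with 2-(trimethylsilyl)ethyl (TMSE) acrylate, followed by SN2′ bromination.
3. Ring A with C1, C10 and C8 already set is cut out of (R)-Wieland–Miescher ketone (1-ketone reduction, α′-hydroxylation at C8, oxidative cleavage of the C5=C6 enone). C15 enters by enolate alkylation at C4, C6 by methylenation–hydroboration at C5.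
4. After ring closure: 6-O-silylation, 8-O-acylation with O-silyl 2-(hydroxymethyl)acrylic acid, C15 oxidation, fluoride deprotection.
5. Ring order: ring A is carried from the starting material; ring B is closed in the key step.

Key step: step 15

Remark: locants are eudesmane numbers, with β the face of the C10 methyl; (R)-(−)-Wieland–Miescher ketone is taken as purchased, and 4-methoxybenzyl chloromethyl ether is freshly made (PMBOCH2SMe, SO2Cl2) and used as a reagent.

**Route**

Step 1
Reactants: 1 (R)-(−)-Wieland–Miescher ketone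
Product: 2 (4aR,5R)-5-hydroxy-4a-methyl-4,4a,5,6,7,8-hexahydronaphthalen-2(3H)-one
Conditions: NaBH4 (0.3 equiv), EtOH, −10 °C
Reagents that add atoms: none
Why: Chemoselective borohydride reduction of the saturated C1 ketone in the presence of the enone, with hydride entering axially, anti to the angular methyl, so that the new hydroxyl should be equatorial and cis to the C10 methyl (1β, 1R).

Step 2
Reactants: 2 (4aR,5R)-5-hydroxy-4a-methyl-4,4a,5,6,7,8-hexahydronaphthalen-2(3H)-one
Product: 3 (4aR,5R)-5-(tert-butyldimethylsilyloxy)-4a-methyl-4,4a,5,6,7,8-hexahydronaphthalen-2(3H)-one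
Conditions: TBSCl, imidazole, DMF, 35 °C
Reagents that add atoms: tert-butyldimethylsilyl chloride, CC(C)(C)[Si](C)(C)Cl
Why: Standard imidazole-promoted silylation of the neopentyl secondary alcohol, giving a TBS ether meant to last until the final step.

Step 3
Reactants: 3 (4aR,5R)-5-(tert-butyldimethylsilyloxy)-4a-methyl-4,4a,5,6,7,8-hexahydronaphthalen-2(3H)-one
Product: 5 (3S,4aR,5R)-5-(tert-butyldimethylsilyloxy)-3-hydroxy-4a-methyl-4,4a,5,6,7,8-hexahydronaphthalen-2(3H)-one (8α-hydroxy enone), via potassium dienolate 4 (not isolated)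
Conditions: KHMDS, THF, −78 °C; then 2-(phenylsulfonyl)-3-phenyloxaziridine, −78 °C; aq. NH4Cl
Reagents that add atoms: 2-(phenylsulfonyl)-3-phenyloxaziridine (Davis reagent), O=S(=O)(c1ccccc1)N1OC1c1ccccc1
Why: Kinetic α′-deprotonation of the enone at C8 and Davis enolate hydroxylation, the oxidant approaching the α face because the pseudo-axial C10 methyl is 1,3 to C8 on the β face, which should give the equatorial 8α-carbinol (8S), also the thermodynamic epimer next to the ketone.

Step 4
Reactants: 5 (3S,4aR,5R)-5-(tert-butyldimethylsilyloxy)-3-hydroxy-4a-methyl-4,4a,5,6,7,8-hexahydronaphthalen-2(3H)-one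
Product: 6 (3S,4aR,5R)-5-(tert-butyldimethylsilyloxy)-4a-methyl-3-(triethylsilyloxy)-4,4a,5,6,7,8-hexahydronaphthalen-2(3H)-one
Conditions: TESCl, imidazole, CH2Cl2, 0 °C → rt
Reagents that add atoms: chlorotriethylsilane, CC[Si](Cl)(CC)CC
Why: Routine silylation of the α-hydroxy ketone; TES is chosen for O8 because it must later be removed in the presence of TBS ethers.

Step 5
Reactants: 6 (3S,4aR,5R)-5-(tert-butyldimethylsilyloxy)-4a-methyl-3-(triethylsilyloxy)-4,4a,5,6,7,8-hexahydronaphthalen-2(3H)-one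
Product: 7 (2S)-3-[(1S,2R)-2-(tert-butyldimethylsilyloxy)-1-methyl-6-oxocyclohexyl]-2-(triethylsilyloxy)propanoic acid
Conditions: RuCl3·xH2O (cat.), NaIO4, EtOAc/MeCN/H2O, 0 °C → rt
Reagents that add atoms: sodium periodate, [Na+].[O-]I(=O)(=O)=O; water, O
Why: Ruthenium tetroxide cleavage (Sharpless conditions) of the C5=C6 enone double bond with oxidative loss of C6 as CO2, the classical enone-to-keto-acid degradation, should leave the C5 ketone and the C7 acid without touching any stereocentre.

Step 6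
Reactants: 7 (2S)-3-[(1S,2R)-2-(tert-butyldimethylsilyloxy)-1-methyl-6-oxocyclohexyl]-2-(triethylsilyloxy)propanoic acid
Product: 8 methyl (2S)-3-[(1S,2R)-2-(tert-butyldimethylsilyloxy)-1-methyl-6-oxocyclohexyl]-2-(triethylsilyloxy)propanoate
Conditions: TMSCHN2, toluene/MeOH, 0 °C
Reagents that add atoms: (trimethylsilyl)diazomethane, C[Si](C)(C)C=[N+]=[N-]
Why: Diazoalkane esterification under neutral conditions that spare both silyl ethers and the α-silyloxy stereocentre.

Step 7
Reactants: 8 methyl (2S)-3-[(1S,2R)-2-(tert-butyldimethylsilyloxy)-1-methyl-6-oxocyclohexyl]-2-(triethylsilyloxy)propanoate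
Product: 10 methyl (2S)-3-[(1S,2R,5S)-2-(tert-butyldimethylsilyloxy)-5-[(4-methoxybenzyloxy)methyl]-1-methyl-6-oxocyclohexyl]-2-(triethylsilyloxy)propanoate (4α-CH2OPMB), via lithium enolate 9 (not isolated)
Conditions: LDA, THF, −78 °C; then PMBOCH2Cl, −78 → −40 °C
Reagents that add atoms: 4-methoxybenzyl chloromethyl ether, COc1ccc(COCCl)cc1
Why: Enolate alkylation: LDA enolises the ketone at C4, its only α-CH2 (the ester α-H is less acidic and shielded by OTES), and the chloromethyl ether should attack opposite the pseudo-axial C10 methyl to give the equatorial 4α-substituent, which is also the thermodynamic epimer.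

Step 8
Reactants: 10 methyl (2S)-3-[(1S,2R,5S)-2-(tert-butyldimethylsilyloxy)-5-[(4-methoxybenzyloxy)methyl]-1-methyl-6-oxocyclohexyl]-2-(triethylsilyloxy)propanoate
Product: 11 C5-methylidene compound (as 10 with C5=CH2 in place of C5=O)
Conditions: Zn, CH2Br2, TiCl4 (Takai–Lombardo reagent), THF/CH2Cl2, 0 °C → rt
Reagents that add atoms: dibromomethane, BrCBr
Why: Takai–Lombardo methylenation is non-basic, so the β-alkoxy ketone should neither epimerise at C4 nor eliminate PMBOH, and it leaves the methyl ester alone while still reacting with hindered ketones.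

Step 9
Reactants: 11 C5-methylidene compound
Product: 13 C6 primary alcohol (ring A: 1β-OTBS, 10β-CH3, 5β-CH2OH with 5α-H, 4α-CH2OPMB; arm C9H2–C8H(OTES)–CO2Me), via B-alkyl-9-BBN adduct 12 (not isolated)
Conditions: 9-BBN, THF, 0 → 60 °C; then NaBO3·4H2O, H2O, rt
Reagents that add atoms: sodium perborate, [Na+].[O-]B1OO1
Why: Hydroboration–oxidation puts boron on terminal C6 and delivers hydrogen to C5 from the α face, because the axial C10 methyl on the neighbouring carbon shields the β face, which should give 5α-H with the CH2OH arm equatorial and trans to both neighbours; the ester is inert to 9-BBN.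

Step 10
Reactants: 13 C6 primary alcohol
Product: 14 C7 aldehyde (as 13 with CHO in place of CO2Me; C6-OH free)
Conditions: DIBAL-H (2.5 equiv), CH2Cl2, −78 °C; Rochelle salt
Reagents that add atoms: none
Why: Partial ester reduction: the chelated aluminium hemiacetal of an α-silyloxy ester is stable at −78 °C and releases the aldehyde only on work-up, while the free C6 hydroxyl merely consumes one hydride.

Step 11
Reactants: 15 acryloyl chloride; 16 2-(trimethylsilyl)ethanol
Product: 17 2-(trimethylsilyl)ethyl acrylate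
Conditions: Et3N, CH2Cl2, 0 °C
Reagents that add atoms: none
Why: Acylation of the primary alcohol by the acid chloride with an amine base.

Step 12
Reactants: 14 C7 aldehyde; 17 2-(trimethylsilyl)ethyl acrylate
Product: 18 Baylis–Hillman adduct (C7 carbinol, both epimers; C6-OH free)
Conditions: 3-hydroxyquinuclidine (0.5 equiv), neat 17 (excess), rt
Reagents that add atoms: none
Why: Morita–Baylis–Hillman reaction, in which the amine–acrylate zwitterion adds to the C7 aldehyde (activated by the α-silyloxy group); the new C7 carbinol centre is erased in step 14, and the weakly basic conditions should spare C8.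

Step 13
Reactants: 18 Baylis–Hillman adduct
Product: 19 C6 aldehyde (5β-CHO) with the C7 allylic carbinol retained
Conditions: TEMPO (cat.), PhI(OAc)2, CH2Cl2, rt
Reagents that add atoms: none
Why: Oxoammonium (TEMPO) oxidation takes primary alcohols much faster than the hindered, electron-poor Baylis–Hillman carbinol and is not basic, so C5 should keep its configuration.

Step 14
Reactants: 19 C6 aldehyde with C7 allylic carbinol
Product: 20 ring-A C6 aldehyde carrying the (8S)-8-triethylsilyloxy (Z)-2-(bromomethyl)enoate arm (TMSE ester; 1β-OTBS, 4α-CH2OPMB)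
Conditions: NBS, Me2S, CH2Cl2, −20 → 0 °C
Reagents that add atoms: N-bromosuccinimide, O=C1CCC(=O)N1Br
Why: Corey–Kim-type activation of the Baylis–Hillman hydroxyl followed by SN2′ attack of bromide at C13 should give the conjugated, thermodynamically preferred (Z)-2-(bromomethyl)enoate, with aldehyde and silyl ethers untouched.

Step 15
Reactants: 20 ring-A C6 aldehyde with the (Z)-2-(bromomethyl)enoate arm
Product: 22 2-(trimethylsilyl)ethyl 6α-hydroxy-1β-(tert-butyldimethylsilyloxy)-15-(4-methoxybenzyloxy)-8α-(triethylsilyloxy)eudesm-11(13)-en-12-oate (5α-H and 7α-H and 4β-H), via allylchromium(III) species 21 (not isolated)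
Conditions: CrCl2 (8 equiv), THF, rt, slow addition of 20 (final 0.003 M); aq. NH4Cl
Reagents that add atoms: none
Why: Cr(II) reduces the allylic C–Br bond in two one-electron steps to the 2-(alkoxycarbonyl)allylchromium(III) 21, which adds through its γ-carbon C7 to the C6 aldehyde in a closed six-membered Zimmerman–Traxler transition state with allylic transposition, so that C6–C7 forms and the C11=C13 methylene appears (intramolecular Nozaki–Hiyama–Kishi/Barbier allylation, a known reaction type for 2-(bromomethyl)acrylates and aldehydes). Ring B closes by 6-exo-trig attack on the carbonyl as a chair fused trans to ring A, because the C5 and C10 arms are trans-diequatorial. C6 and C7 are set together: the Zimmerman–Traxler ring is fused to the nascent ring B across C6–C7, and only the trans-fused chair–chair array, with O6 and C11 equatorial, keeps ring B a chair with the 8-OTES group equatorial, which should give 6α-OH (6R) and 7α-H (7S). That array needs the allylchromium isomer with C8 trans to C13; allylchromium(III) species interconvert by σ–π–σ shifts, so the (Z)-geometry of the bromide should not be carried through. The step needs 6,7-anti selectivity and reaction at the allyl bromide only; the neutral conditions, the preorganised arms and high dilution (against Wurtz-type dimerisation) should secure this, and the chromium alkoxide should not lactonise onto the TMSE ester because that lactone would be trans-fused.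

Step 16
Reactants: 22 6α-hydroxy-8α-triethylsilyloxy eudesmane ester
Product: 23 6α-O-TBS ether of 22
Conditions: TBSOTf, 2,6-lutidine, CH2Cl2, −78 → 0 °C
Reagents that add atoms: tert-butyldimethylsilyl triflate, CC(C)(C)[Si](C)(C)OS(=O)(=O)C(F)(F)F
Why: Silyl triflate silylation of the hindered equatorial 6-OH, which marks O6 so that O8 can be freed alone.

Step 17
Reactants: 23 6α-O-TBS ether
Product: 24 8α-alcohol (1β,6α-bis-OTBS, 15-OPMB, TMSE ester)
Conditions: HF·pyridine, pyridine, THF, 0 °C
Reagents that add atoms: none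
Why: Selective desilylation: buffered HF·pyridine cleaves the secondary triethylsilyl ether much faster than the two hindered TBS ethers and does not attack the TMSE ester.

Step 18
Reactants: 25 ethyl 2-(hydroxymethyl)acrylate
Product: 26 ethyl 2-[(tert-butyldimethylsilyloxy)methyl]acrylate
Conditions: TBSCl, imidazole, CH2Cl2, 0 °C → rt
Reagents that add atoms: tert-butyldimethylsilyl chloride, CC(C)(C)[Si](C)(C)Cl
Why: Routine silylation of the primary allylic alcohol.

Step 19
Reactants: 26 ethyl 2-[(tert-butyldimethylsilyloxy)methyl]acrylate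
Product: 27 2-[(tert-butyldimethylsilyloxy)methyl]acrylic acid
Conditions: LiOH·H2O, THF/H2O, 0 °C → rt; then 1 M HCl to pH 4, 0 °C
Reagents that add atoms: lithium hydroxide, [Li+].[OH-]
Why: Saponification of the ethyl ester; the primary TBS ether should survive cold hydroxide and brief mild acidification.

Step 20
Reactants: 24 8α-alcohol; 27 2-[(tert-butyldimethylsilyloxy)methyl]acrylic acid
Product: 28 8α-O-{2-[(tert-butyldimethylsilyloxy)methyl]acryloyl} ester (1β,6α-bis-OTBS, 15-OPMB, TMSE ester)
Conditions: DCC, DMAP (cat.), CH2Cl2, 0 °C → rt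
Reagents that add atoms: none
Why: Steglich esterification of the equatorial 8-OH, an acyl transfer at oxygen that leaves C8 unchanged.

Step 21
Reactants: 28 8α-O-acyl ester
Product: 29 C15 primary alcohol
Conditions: DDQ, CH2Cl2/pH 7 buffer, 0 °C → rt
Reagents that add atoms: none
Why: Oxidative PMB ether cleavage by DDQ via the benzylic cation; silyl ethers, esters and the electron-poor alkenes should not react.

Step 22
Reactants: 29 C15 primary alcohol
Product: 30 C15 aldehyde (4α-CHO; fully protected target)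
Conditions: Dess–Martin periodinane, NaHCO3, CH2Cl2, 0 °C → rt
Reagents that add atoms: none
Why: Dess–Martin oxidation under buffered, non-basic conditions; the equatorial 4α-aldehyde is also the stable epimer, so C4 should hold.

Step 23
Reactants: 30 C15 aldehyde
Product: 31 8α-[2-(hydroxymethyl)acryloyloxy]-1β,6α-dihydroxy-15-oxoeudesm-11(13)-en-12-oic acid (CNP0599450.1)
Conditions: TASF, DMF, 0 °C → rt; aq. NH4Cl
Reagents that add atoms: none
Why: Fluoride-induced fragmentation of the TMSE ester (loss of ethylene) should come first, so that C12 is a carboxylate and no longer an acylating agent when O6 is freed, and the same reagent then removes the three TBS ethers under neutral, anhydrous conditions that should spare the acrylate ester and the aldehyde.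

**Compound list**
1 | (R)-(−)-Wieland–Miescher ketone, (8aR)-8a-methyl-3,4,8,8a-tetrahydronaphthalene-1,6(2H,7H)-dione | C1[C@]2(C)C(=CC(=O)C1)CCCC2=O | starting material
2 | (4aR,5R)-5-hydroxy-4a-methyl-4,4a,5,6,7,8-hexahydronaphthalen-2(3H)-one | C1[C@]2(C)C(=CC(=O)C1)CCC[C@H]2O | intermediate
3 | (4aR,5R)-5-(tert-butyldimethylsilyloxy)-4a-methyl-4,4a,5,6,7,8-hexahydronaphthalen-2(3H)-one | C1[C@]2(C)C(=CC(=O)C1)CCC[C@H]2O[Si](C)(C)C(C)(C)C | intermediate
4 | potassium cross-conjugated dienolate of 3 (O–C7=C8, C5=C6) | C1[C@]2(C)C(=CC([O-])=C1)CCC[C@H]2O[Si](C)(C)C(C)(C)C.[K+] | intermediate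
5 | (3S,4aR,5R)-5-(tert-butyldimethylsilyloxy)-3-hydroxy-4a-methyl-4,4a,5,6,7,8-hexahydronaphthalen-2(3H)-one | C1[C@]2(C)C(=CC(=O)[C@H]1O)CCC[C@H]2O[Si](C)(C)C(C)(C)C | intermediate
6 | (3S,4aR,5R)-5-(tert-butyldimethylsilyloxy)-4a-methyl-3-(triethylsilyloxy)-4,4a,5,6,7,8-hexahydronaphthalen-2(3H)-one | C1[C@]2(C)C(=CC(=O)[C@H]1O[Si](CC)(CC)CC)CCC[C@H]2O[Si](C)(C)C(C)(C)C | intermediate
7 | (2S)-3-[(1S,2R)-2-(tert-butyldimethylsilyloxy)-1-methyl-6-oxocyclohexyl]-2-(triethylsilyloxy)propanoic acid | OC(=O)[C@@H](O[Si](CC)(CC)CC)C[C@]1(C)C(=O)CCC[C@H]1O[Si](C)(C)C(C)(C)C | intermediate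
8 | methyl (2S)-3-[(1S,2R)-2-(tert-butyldimethylsilyloxy)-1-methyl-6-oxocyclohexyl]-2-(triethylsilyloxy)propanoate | COC(=O)[C@@H](O[Si](CC)(CC)CC)C[C@]1(C)C(=O)CCC[C@H]1O[Si](C)(C)C(C)(C)C | intermediate
9 | lithium enolate of 8 (C5–OLi, C4=C5) | COC(=O)[C@@H](O[Si](CC)(CC)CC)C[C@]1(C)C([O-])=CCC[C@H]1O[Si](C)(C)C(C)(C)C.[Li+] | intermediate
10 | methyl (2S)-3-[(1S,2R,5S)-2-(tert-butyldimethylsilyloxy)-5-[(4-methoxybenzyloxy)methyl]-1-methyl-6-oxocyclohexyl]-2-(triethylsilyloxy)propanoate | COC(=O)[C@@H](O[Si](CC)(CC)CC)C[C@]1(C)C(=O)[C@H](COCc2ccc(OC)cc2)CC[C@H]1O[Si](C)(C)C(C)(C)C | intermediate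
11 | C5-methylidene analogue of 10 (C5=CH2) | COC(=O)[C@@H](O[Si](CC)(CC)CC)C[C@]1(C)C(=C)[C@H](COCc2ccc(OC)cc2)CC[C@H]1O[Si](C)(C)C(C)(C)C | intermediate
12 | B-(C6-alkyl)-9-borabicyclo[3.3.1]nonane adduct of 11 (5α-H) | COC(=O)[C@@H](O[Si](CC)(CC)CC)C[C@]1(C)[C@@H](CB2C3CCCC2CCC3)[C@H](COCc2ccc(OC)cc2)CC[C@H]1O[Si](C)(C)C(C)(C)C | intermediate
13 | C6 primary alcohol: methyl ester arm, ring A with 1β-OTBS, 10β-CH3, 5β-CH2OH, 4α-CH2OPMB | COC(=O)[C@@H](O[Si](CC)(CC)CC)C[C@]1(C)[C@@H](CO)[C@H](COCc2ccc(OC)cc2)CC[C@H]1O[Si](C)(C)C(C)(C)C | intermediate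
14 | C7 aldehyde (8S, α-triethylsilyloxy) with free C6-OH | O=C[C@@H](O[Si](CC)(CC)CC)C[C@]1(C)[C@@H](CO)[C@H](COCc2ccc(OC)cc2)CC[C@H]1O[Si](C)(C)C(C)(C)C | intermediate
15 | acryloyl chloride | C=CC(=O)Cl | starting material
16 | 2-(trimethylsilyl)ethanol | OCC[Si](C)(C)C | starting material
17 | 2-(trimethylsilyl)ethyl acrylate | C=CC(=O)OCC[Si](C)(C)C | intermediate
18 | Baylis–Hillman adduct (C7 carbinol epimers, C6-OH free, TMSE 2-methylidene ester) | C=C(C(=O)OCC[Si](C)(C)C)C(O)[C@@H](O[Si](CC)(CC)CC)C[C@]1(C)[C@@H](CO)[C@H](COCc2ccc(OC)cc2)CC[C@H]1O[Si](C)(C)C(C)(C)C | intermediate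
19 | C6 aldehyde of 18 (5β-CHO, C7 carbinol epimers) | C=C(C(=O)OCC[Si](C)(C)C)C(O)[C@@H](O[Si](CC)(CC)CC)C[C@]1(C)[C@@H](C=O)[C@H](COCc2ccc(OC)cc2)CC[C@H]1O[Si](C)(C)C(C)(C)C | intermediate
20 | ring-A C6 aldehyde with the (8S)-8-triethylsilyloxy (Z)-2-(bromomethyl)enoate arm, TMSE ester (key-step precursor) | CC[Si](CC)(CC)O[C@H](/C=C(\CBr)C(=O)OCC[Si](C)(C)C)C[C@]1(C)[C@@H](C=O)[C@H](COCc2ccc(OC)cc2)CC[C@H]1O[Si](C)(C)C(C)(C)C | intermediate
21 | 2-(alkoxycarbonyl)allylchromium(III) dichloride from 20 (alkene geometry mobile) | CC[Si](CC)(CC)O[C@H](C=C(C[Cr](Cl)Cl)C(=O)OCC[Si](C)(C)C)C[C@]1(C)[C@@H](C=O)[C@H](COCc2ccc(OC)cc2)CC[C@H]1O[Si](C)(C)C(C)(C)C | intermediate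
22 | 2-(trimethylsilyl)ethyl 6α-hydroxy-1β-(tert-butyldimethylsilyloxy)-15-(4-methoxybenzyloxy)-8α-(triethylsilyloxy)eudesm-11(13)-en-12-oate (key-step product) | CC[Si](CC)(CC)O[C@H]1C[C@]2(C)[C@@H]([C@@H](O)[C@@H]1C(=C)C(=O)OCC[Si](C)(C)C)[C@H](COCc3ccc(OC)cc3)CC[C@H]2O[Si](C)(C)C(C)(C)C | intermediate
23 | 6α-O-TBS ether of 22 | CC[Si](CC)(CC)O[C@H]1C[C@]2(C)[C@@H]([C@@H](O[Si](C)(C)C(C)(C)C)[C@@H]1C(=C)C(=O)OCC[Si](C)(C)C)[C@H](COCc3ccc(OC)cc3)CC[C@H]2O[Si](C)(C)C(C)(C)C | intermediate
24 | 8α-alcohol (1β,6α-bis-OTBS, 15-OPMB, TMSE ester) | O[C@H]1C[C@]2(C)[C@@H]([C@@H](O[Si](C)(C)C(C)(C)C)[C@@H]1C(=C)C(=O)OCC[Si](C)(C)C)[C@H](COCc3ccc(OC)cc3)CC[C@H]2O[Si](C)(C)C(C)(C)C | intermediate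
25 | ethyl 2-(hydroxymethyl)acrylate | C=C(CO)C(=O)OCC | starting material
26 | ethyl 2-[(tert-butyldimethylsilyloxy)methyl]acrylate | C=C(CO[Si](C)(C)C(C)(C)C)C(=O)OCC | intermediate
27 | 2-[(tert-butyldimethylsilyloxy)methyl]acrylic acid | C=C(CO[Si](C)(C)C(C)(C)C)C(=O)O | intermediate
28 | 8α-O-{2-[(tert-butyldimethylsilyloxy)methyl]acryloyl} ester (1β,6α-bis-OTBS, 15-OPMB, TMSE ester) | C=C(CO[Si](C)(C)C(C)(C)C)C(=O)O[C@H]1C[C@]2(C)[C@@H]([C@@H](O[Si](C)(C)C(C)(C)C)[C@@H]1C(=C)C(=O)OCC[Si](C)(C)C)[C@H](COCc3ccc(OC)cc3)CC[C@H]2O[Si](C)(C)C(C)(C)C | intermediate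
29 | C15 primary alcohol of 28 | C=C(CO[Si](C)(C)C(C)(C)C)C(=O)O[C@H]1C[C@]2(C)[C@@H]([C@@H](O[Si](C)(C)C(C)(C)C)[C@@H]1C(=C)C(=O)OCC[Si](C)(C)C)[C@H](CO)CC[C@H]2O[Si](C)(C)C(C)(C)C | intermediate
30 | C15 aldehyde (4α-CHO), fully protected target | C=C(CO[Si](C)(C)C(C)(C)C)C(=O)O[C@H]1C[C@]2(C)[C@@H]([C@@H](O[Si](C)(C)C(C)(C)C)[C@@H]1C(=C)C(=O)OCC[Si](C)(C)C)[C@H](C=O)CC[C@H]2O[Si](C)(C)C(C)(C)C | intermediate
31 | 8α-[2-(hydroxymethyl)acryloyloxy]-1β,6α-dihydroxy-15-oxoeudesm-11(13)-en-12-oic acid (CNP0599450.1) | C=C(CO)C(=O)O[C@H]1C[C@]2(C)[C@@H]([C@@H](O)[C@@H]1C(=C)C(=O)O)[C@H](C=O)CC[C@H]2O | target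

**Step count**
Total: 23 steps. Longest linear sequence: 20 steps (steps 1–10, 12–17, 20–23, from 1 to 31); steps 11 and 18–19 are side branches.

**Steps most likely to fail**

Step 15 (key ring closure). Carbon–carbon bond formation may outrun the E/Z equilibration of the allylchromium, so that the cis-fused transition state delivers a 6,7-syn isomer. Chromium may also shift to C7 and expel the β-silyloxy group to give a diene, or intermolecular coupling may compete with cyclisation. The fallback is a palladium-catalysed umpolung allylation, which changes both the precursor and the way the allyl nucleophile is generated. It sets out from 19: acetylation (Ac2O, pyridine, DMAP) gives the Baylis–Hillman acetate F1. Pd(PPh3)4 (cat.) and Et2Zn in THF then turn the π-allylpalladium into the configurationally mobile allyl(ethyl)zinc species F2, which should add through C7 to the C6 aldehyde via the same chair–chair array. The fallback comes back to the route at 22.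

Step 12 (Baylis–Hillman reaction). Addition to the hindered α-silyloxy aldehyde may be slow, and over the long reaction time C8 may epimerise or the free C6 hydroxyl may add to the acrylate. The fallback is an aluminium-mediated reductive aldol, which sets out from 14 and 16. Esterification of 16 with propiolic acid (DCC, DMAP cat.) gives 2-(trimethylsilyl)ethyl propiolate F3. Hydroalumination with DIBAL-H/HMPA gives the α-(diisobutylalumino)acrylate F4, used in excess because the free hydroxyl consumes one equivalent, and this should add to the C7 aldehyde at low temperature. The fallback comes back to the route at 18.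

Step 8 (methylenation). The 2,2,6-trisubstituted ketone may resist methylenation, or the Lewis-acidic titanium reagent may strip the PMB or TES ether. The fallback builds C6 by epoxide rearrangement and sets out from 10. Dimethylsulfonium methylide (Me3S+ I−, KHMDS, THF, −10 °C; Corey–Chaykovsky) should add from the α face to give the spiro-epoxide F5. Methylaluminium bis(4-bromo-2,6-di-tert-butylphenoxide) at −78 °C should open it at C5 with a 1,2-hydride shift (Meinwald rearrangement) to the 5β-aldehyde F6, which can be equilibrated with DBU if needed. NaBH4 in MeOH at 0 °C then reduces the aldehyde beside the methyl ester. The fallback comes back to the route at 13.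

**Further compounds**
F1 | step 15 | Baylis–Hillman acetate of 19 (C7-OAc, C6 aldehyde) | C=C(C(=O)OCC[Si](C)(C)C)C(OC(C)=O)[C@@H](O[Si](CC)(CC)CC)C[C@]1(C)[C@@H](C=O)[C@H](COCc2ccc(OC)cc2)CC[C@H]1O[Si](C)(C)C(C)(C)C
F2 | step 15 | allyl(ethyl)zinc species from F1 (zinc on C13, alkene geometry mobile) | CC[Zn]CC(C(=O)OCC[Si](C)(C)C)=C[C@@H](O[Si](CC)(CC)CC)C[C@]1(C)[C@@H](C=O)[C@H](COCc2ccc(OC)cc2)CC[C@H]1O[Si](C)(C)C(C)(C)C
F3 | step 12 | 2-(trimethylsilyl)ethyl propiolate | C#CC(=O)OCC[Si](C)(C)C
F4 | step 12 | 2-(trimethylsilyl)ethyl 2-(diisobutylalumino)acrylate | C=C([Al](CC(C)C)CC(C)C)C(=O)OCC[Si](C)(C)C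
F5 | step 8 | C5 spiro-epoxide of 10 (CH2 on the α face, O on the β face) | COC(=O)[C@@H](O[Si](CC)(CC)CC)C[C@]1(C)[C@]2(CO2)[C@H](COCc3ccc(OC)cc3)CC[C@H]1O[Si](C)(C)C(C)(C)C
F6 | step 8 | 5β-carbaldehyde with methyl ester arm (C6 aldehyde, C7 ester) | COC(=O)[C@@H](O[Si](CC)(CC)CC)C[C@]1(C)[C@@H](C=O)[C@H](COCc2ccc(OC)cc2)CC[C@H]1O[Si](C)(C)C(C)(C)C
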